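## Retrosynthetic overview

1. Target ⇐ bis-MOM 8-formyl isoflavan ⇐ (3R)-8-bromo isoflavan (Br/Li exchange, DMF); the two MOM groups come off last.
2. The pyran ring is the only ring made (both benzene rings are bought); it is closed late by Mitsunobu etherification O1–C2 of a phenol/primary alcohol.
3. That phenol-alcohol ⇐ syn-aldol adduct, by one-pot reductive auxiliary removal and o-quinone-methide deoxygenation of the benzylic OH (triggered by an ortho O-Boc group).
4. Key C3–C4 bond ⇐ Evans boron aldol between the N-(arylacetyl)-(S)-4-benzyloxazolidinone (ring B) and an O-Boc salicylaldehyde (ring A); this sets C3.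
5. Ring A aldehyde ⇐ 5-methoxyresorcinol (ortho-lithiation/bromination, Vilsmeier); ring B acid ⇐ 3-methoxyphenol (ortho-lithiation/prenylation, ortho-lithiation/hydroxyethylation, oxidation).

Assumption and abbreviations: the stereocentre in the SMILES is read as (3R); Ar = 4-methoxy-2-(methoxymethoxy)-3-(3-methylbut-2-en-1-yl)phenyl, MOM = CH2OCH3, Boc = CO2t-Bu.

## Route

**Ring A aldehyde**

Step 1
Reactants: 1 5-methoxybenzene-1,3-diol
Product: 2 1-methoxy-3,5-bis(methoxymethoxy)benzene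
Conditions: NaH (2.4 equiv), MOMCl (2.4 equiv), DMF, 0 °C → rt
Reagents that add atoms: chloromethyl methyl ether (MOMCl), COCCl
Why: Williamson O-alkylation of both phenoxides installs the two MOM ethers that direct the next metalation.

Step 2
Reactants: 2 1-methoxy-3,5-bis(methoxymethoxy)benzene
Product: 4 2-bromo-5-methoxy-1,3-bis(methoxymethoxy)benzene, via aryllithium 3 (not isolated)
Conditions: n-BuLi (1.1 equiv), THF, 0 °C, 1 h; BrCCl2CCl2Br (1.2 equiv), −78 °C → rt
Reagents that add atoms: 1,2-dibromo-1,1,2,2-tetrachloroethane, BrC(Cl)(Cl)C(Cl)(Cl)Br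
Why: Directed ortho-metalation takes the C–H flanked by the two chelating OMOM groups, and bromine transfer to the aryllithium gives a symmetric bromide that removes later regiochemical ambiguity.

Step 3
Reactants: 4 2-bromo-5-methoxy-1,3-bis(methoxymethoxy)benzene
Product: 5 2-bromo-5-methoxybenzene-1,3-diol
Conditions: conc. HCl (cat.), MeOH, 45 °C
Reagents that add atoms: none
Why: Acid-catalysed acetal exchange with methanol cleaves both MOM ethers, and aryl bromide and methyl ether are inert.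

Step 4
Reactants: 5 2-bromo-5-methoxybenzene-1,3-diol
Product: 7 3-bromo-2,4-dihydroxy-6-methoxybenzaldehyde, via iminium salt 6 (not isolated)
Conditions: POCl3 (1.2 equiv), DMF (1.5 equiv), MeCN, 0 °C → rt; then H2O, 50 °C
Reagents that add atoms: N,N-dimethylformamide (DMF), CN(C)C=O; water, O
Why: Vilsmeier–Haack formylation can only occur at the two equivalent free positions (ortho/para to the hydroxyls), so a single aldehyde results after hydrolysis of the iminium salt.

Step 5
Reactants: 7 3-bromo-2,4-dihydroxy-6-methoxybenzaldehyde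
Product: 8 3-bromo-2-hydroxy-6-methoxy-4-(methoxymethoxy)benzaldehyde
Conditions: MOMCl (1.05 equiv), K2CO3 (1.2 equiv), acetone, 0 °C → rt
Reagents that add atoms: chloromethyl methyl ether (MOMCl), COCCl
Why: Selective Williamson etherification of the 4-OH (para to CHO, not hydrogen-bonded) while the 2-OH stays locked in the chelate with the aldehyde.

Step 6
Reactants: 8 3-bromo-2-hydroxy-6-methoxy-4-(methoxymethoxy)benzaldehyde
Product: 9 tert-butyl [2-bromo-6-formyl-5-methoxy-3-(methoxymethoxy)phenyl] carbonate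
Conditions: Boc2O (1.3 equiv), DMAP (0.1 equiv), i-Pr2NEt, THF, rt
Reagents that add atoms: di-tert-butyl dicarbonate (Boc2O), CC(C)(C)OC(=O)OC(=O)OC(C)(C)C
Why: DMAP-catalysed O-acylation gives the ortho-OBoc salicylaldehyde, which is more electrophilic than the phenol and carries the trigger for the later deoxygenation.

**Ring B imide**

Step 7
Reactants: 10 3-methoxyphenol
Product: 11 1-methoxy-3-(methoxymethoxy)benzene
Conditions: NaH (1.2 equiv), MOMCl (1.2 equiv), DMF, 0 °C → rt
Reagents that add atoms: chloromethyl methyl ether (MOMCl), COCCl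
Why: Williamson O-alkylation protects the phenol as the MOM ether needed as a metalation director.

Step 8
Reactants: 11 1-methoxy-3-(methoxymethoxy)benzene
Product: 13 1-methoxy-3-(methoxymethoxy)-2-(3-methylbut-2-en-1-yl)benzene, via aryllithium 12 (not isolated)
Conditions: n-BuLi (1.1 equiv), THF, 0 °C → rt, 1 h; prenyl bromide (1.2 equiv), −78 °C → rt
Reagents that add atoms: 1-bromo-3-methylbut-2-ene (prenyl bromide), CC(C)=CCBr
Why: Directed ortho-metalation occurs at the position between OMOM and OMe (cooperative directing), and the aryllithium is alkylated by SN2 attack on the primary allylic bromide.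

Step 9
Reactants: 13 1-methoxy-3-(methoxymethoxy)-2-(3-methylbut-2-en-1-yl)benzene
Product: 15 2-Ar-ethan-1-ol, via aryllithium 14 (not isolated)
Conditions: n-BuLi (1.2 equiv), THF, −20 → 0 °C, 1 h; ethylene oxide (3 equiv, solution in THF), −78 °C → rt; H2O
Reagents that add atoms: ethylene oxide (oxirane), C1CO1
Why: A second directed ortho-metalation goes ortho to OMOM (stronger director than OMe, its other ortho site is blocked), and the aryllithium opens the epoxide to give the two-carbon alcohol.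

Step 10
Reactants: 15 2-Ar-ethan-1-ol
Product: 16 2-Ar-acetaldehyde
Conditions: Dess–Martin periodinane (1.2 equiv), CH2Cl2, 0 °C → rt
Reagents that add atoms: none
Why: Dess–Martin oxidation stops cleanly at the aldehyde under near-neutral conditions that spare the MOM ether and the prenyl alkene.

Step 11
Reactants: 16 2-Ar-acetaldehyde
Product: 17 2-Ar-acetic acid
Conditions: NaClO2, NaH2PO4, 2-methylbut-2-ene (15 equiv), t-BuOH/H2O, 0 °C → rt
Reagents that add atoms: sodium chlorite, [Na+].[O-]Cl=O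
Why: Pinnick oxidation converts the aldehyde to the acid, with the excess alkene scavenger taking up HOCl so that the prenyl group and the electron-rich ring are not chlorinated.

Step 12
Reactants: 17 2-Ar-acetic acid; 18 (4S)-4-benzyl-1,3-oxazolidin-2-one
Product: 20 (4S)-4-benzyl-3-(2-Ar-acetyl)-1,3-oxazolidin-2-one, via mixed pivalic anhydride 19 (not isolated)
Conditions: PivCl (1.1 equiv), Et3N (2.5 equiv), THF, −20 °C; then 18, LiCl (1.2 equiv), −20 °C → rt
Reagents that add atoms: none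
Why: N-acylation of the oxazolidinone through the mixed anhydride (LiCl/Et3N protocol) attaches the chiral auxiliary without strong base.

**Fragment union and endgame**

Step 13
Reactants: 20 (4S)-4-benzyl-3-(2-Ar-acetyl)-1,3-oxazolidin-2-one; 9 tert-butyl [2-bromo-6-formyl-5-methoxy-3-(methoxymethoxy)phenyl] carbonate
Product: 22 (4S)-4-benzyl-3-[(2S,3S)-3-{3-bromo-2-[(tert-butoxycarbonyl)oxy]-6-methoxy-4-(methoxymethoxy)phenyl}-3-hydroxy-2-Ar-propanoyl]-1,3-oxazolidin-2-one, via Z-boron enolate 21 (not isolated)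
Conditions: Bu2BOTf (1.2 equiv), i-Pr2NEt (1.4 equiv), CH2Cl2, −78 → 0 °C; 9 (1.1 equiv), −78 → 0 °C; pH 7 buffer, MeOH, 30% H2O2, 0 °C
Reagents that add atoms: none
Why: Evans syn aldol, in which the Z-boron enolate reacts through a Zimmerman–Traxler chair with the aldehyde on the face away from the benzyl group, giving the (2S,3S) adduct whose α-carbon is the future (3R) centre of the isoflavan.

Step 14
Reactants: 22 the syn-aldol adduct
Product: 26 2-bromo-6-[(2R)-3-hydroxy-2-Ar-propyl]-5-methoxy-3-(methoxymethoxy)phenol, via Boc-diol 23 (not isolated), via benzylic carbonate 24 (not isolated), via o-quinone methide 25 (not isolated)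
Conditions: LiBH4 (5 equiv), THF, H2O (1 equiv), 0 °C, 2 h; then rt, 12 h
Reagents that add atoms: none
Why: Hydride first cleaves the imide to the primary alcohol (reductive auxiliary removal); the benzylic alkoxide then takes over the Boc group, the freed phenoxide expels the carbonate to an o-quinone methide, and borohydride reduces it by 1,4-addition (Pettus-type o-quinone-methide reduction), with no bond broken at the stereocentre.

Step 15
Reactants: 26 2-bromo-6-[(2R)-3-hydroxy-2-Ar-propyl]-5-methoxy-3-(methoxymethoxy)phenol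
Product: 28 (3R)-8-bromo-5-methoxy-7-(methoxymethoxy)-3-Ar-3,4-dihydro-2H-1-benzopyran, via alkoxyphosphonium phenoxide 27 (not isolated)
Conditions: PPh3 (1.5 equiv), DIAD (1.5 equiv), THF, 0 °C → rt
Reagents that add atoms: none
Why: Intramolecular Mitsunobu etherification (6-exo displacement at the primary CH2 by the acidic ortho-bromophenol) closes the pyran ring without touching the adjacent stereocentre.

Step 16
Reactants: 28 (3R)-8-bromo-5-methoxy-7-(methoxymethoxy)-3-Ar-3,4-dihydro-2H-1-benzopyran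
Product: 30 (3R)-5-methoxy-7-(methoxymethoxy)-3-Ar-3,4-dihydro-2H-1-benzopyran-8-carbaldehyde, via 8-lithiochromane 29 (not isolated)
Conditions: n-BuLi (1.1 equiv), THF, −78 °C, 15 min; DMF (3 equiv), −78 → 0 °C; H2O
Reagents that add atoms: N,N-dimethylformamide (DMF), CN(C)C=O
Why: Bromine–lithium exchange is faster than any deprotonation at −78 °C and fixes the site, so formylation of the aryllithium with DMF places the aldehyde only at C8.

Step 17
Reactants: 30 (3R)-5-methoxy-7-(methoxymethoxy)-3-Ar-3,4-dihydro-2H-1-benzopyran-8-carbaldehyde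
Product: 31 (3R)-7-hydroxy-3-[2-hydroxy-4-methoxy-3-(3-methylbut-2-en-1-yl)phenyl]-5-methoxy-3,4-dihydro-2H-1-benzopyran-8-carbaldehyde
Conditions: conc. HCl (cat.), MeOH, rt → 40 °C; aqueous work-up
Reagents that add atoms: none
Why: Mild acid-catalysed acetal exchange removes both MOM ethers while methyl ethers, the aldehyde, the prenyl group and the stereocentre stay intact.

## Compound list

1 | 5-methoxybenzene-1,3-diol (5-methoxyresorcinol) | COc1cc(O)cc(O)c1 | starting material
2 | 1-methoxy-3,5-bis(methoxymethoxy)benzene | COCOc1cc(OC)cc(OCOC)c1 | intermediate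
3 | [4-methoxy-2,6-bis(methoxymethoxy)phenyl]lithium (formed in the flask) | [Li]c1c(OCOC)cc(OC)cc1OCOC | intermediate
4 | 2-bromo-5-methoxy-1,3-bis(methoxymethoxy)benzene | COCOc1cc(OC)cc(OCOC)c1Br | intermediate
5 | 2-bromo-5-methoxybenzene-1,3-diol | COc1cc(O)c(Br)c(O)c1 | intermediate
6 | N-[(3-bromo-2,4-dihydroxy-6-methoxyphenyl)methylidene]-N-methylmethanaminium chloride (formed in the flask) | C[N+](C)=Cc1c(OC)cc(O)c(Br)c1O.[Cl-] | intermediate
7 | 3-bromo-2,4-dihydroxy-6-methoxybenzaldehyde | COc1cc(O)c(Br)c(O)c1C=O | intermediate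
8 | 3-bromo-2-hydroxy-6-methoxy-4-(methoxymethoxy)benzaldehyde | COCOc1cc(OC)c(C=O)c(O)c1Br | intermediate
9 | tert-butyl [2-bromo-6-formyl-5-methoxy-3-(methoxymethoxy)phenyl] carbonate | COCOc1cc(OC)c(C=O)c(OC(=O)OC(C)(C)C)c1Br | intermediate
10 | 3-methoxyphenol | COc1cccc(O)c1 | starting material
11 | 1-methoxy-3-(methoxymethoxy)benzene | COCOc1cccc(OC)c1 | intermediate
12 | [2-methoxy-6-(methoxymethoxy)phenyl]lithium (formed in the flask) | [Li]c1c(OC)cccc1OCOC | intermediate
13 | 1-methoxy-3-(methoxymethoxy)-2-(3-methylbut-2-en-1-yl)benzene | COCOc1cccc(OC)c1CC=C(C)C | intermediate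
14 | [4-methoxy-2-(methoxymethoxy)-3-(3-methylbut-2-en-1-yl)phenyl]lithium (formed in the flask) | [Li]c1ccc(OC)c(CC=C(C)C)c1OCOC | intermediate
15 | 2-[4-methoxy-2-(methoxymethoxy)-3-(3-methylbut-2-en-1-yl)phenyl]ethan-1-ol | COCOc1c(CCO)ccc(OC)c1CC=C(C)C | intermediate
16 | 2-[4-methoxy-2-(methoxymethoxy)-3-(3-methylbut-2-en-1-yl)phenyl]acetaldehyde | COCOc1c(CC=O)ccc(OC)c1CC=C(C)C | intermediate
17 | 2-[4-methoxy-2-(methoxymethoxy)-3-(3-methylbut-2-en-1-yl)phenyl]acetic acid | COCOc1c(CC(=O)O)ccc(OC)c1CC=C(C)C | intermediate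
18 | (4S)-4-benzyl-1,3-oxazolidin-2-one | O=C1OC[C@H](Cc2ccccc2)N1 | starting material
19 | 2-Ar-acetic 2,2-dimethylpropanoic anhydride (formed in the flask) | COCOc1c(CC(=O)OC(=O)C(C)(C)C)ccc(OC)c1CC=C(C)C | intermediate
20 | (4S)-4-benzyl-3-(2-Ar-acetyl)-1,3-oxazolidin-2-one | COCOc1c(CC(=O)N2[C@@H](Cc3ccccc3)COC2=O)ccc(OC)c1CC=C(C)C | intermediate
21 | (4S)-4-benzyl-3-[(Z)-2-Ar-1-(dibutylboranyloxy)ethenyl]-1,3-oxazolidin-2-one (formed in the flask) | CCCCB(CCCC)O/C(=C\c1ccc(OC)c(CC=C(C)C)c1OCOC)N1[C@@H](Cc2ccccc2)COC1=O | intermediate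
22 | (4S)-4-benzyl-3-[(2S,3S)-3-{3-bromo-2-[(tert-butoxycarbonyl)oxy]-6-methoxy-4-(methoxymethoxy)phenyl}-3-hydroxy-2-Ar-propanoyl]-1,3-oxazolidin-2-one | O=C1OC[C@H](Cc2ccccc2)N1C(=O)[C@@H](c3ccc(OC)c(CC=C(C)C)c3OCOC)[C@H](O)c4c(OC)cc(OCOC)c(Br)c4OC(=O)OC(C)(C)C | intermediate
23 | tert-butyl {2-bromo-6-[(1S,2R)-1,3-dihydroxy-2-Ar-propyl]-5-methoxy-3-(methoxymethoxy)phenyl} carbonate (formed in the flask) | OC[C@@H](c1ccc(OC)c(CC=C(C)C)c1OCOC)[C@H](O)c2c(OC)cc(OCOC)c(Br)c2OC(=O)OC(C)(C)C | intermediate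
24 | (1S,2R)-1-[3-bromo-2-hydroxy-6-methoxy-4-(methoxymethoxy)phenyl]-3-hydroxy-2-Ar-propyl tert-butyl carbonate (phenoxide in the flask) | OC[C@@H](c1ccc(OC)c(CC=C(C)C)c1OCOC)[C@H](OC(=O)OC(C)(C)C)c2c(OC)cc(OCOC)c(Br)c2O | intermediate
25 | 2-bromo-6-[(2R)-3-hydroxy-2-Ar-propylidene]-5-methoxy-3-(methoxymethoxy)cyclohexa-2,4-dien-1-one (o-quinone methide, alkene geometry not defined, formed in the flask) | OC[C@@H](c1ccc(OC)c(CC=C(C)C)c1OCOC)C=C2C(=O)C(Br)=C(OCOC)C=C2OC | intermediate
26 | 2-bromo-6-[(2R)-3-hydroxy-2-Ar-propyl]-5-methoxy-3-(methoxymethoxy)phenol | OC[C@@H](c1ccc(OC)c(CC=C(C)C)c1OCOC)Cc2c(OC)cc(OCOC)c(Br)c2O | intermediate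
27 | {(2R)-3-[3-bromo-6-methoxy-4-(methoxymethoxy)-2-oxidophenyl]-2-Ar-propoxy}triphenylphosphonium (zwitterion, formed in the flask) | [O-]c1c(Br)c(OCOC)cc(OC)c1C[C@H](c2ccc(OC)c(CC=C(C)C)c2OCOC)CO[P+](c3ccccc3)(c4ccccc4)c5ccccc5 | intermediate
28 | (3R)-8-bromo-5-methoxy-7-(methoxymethoxy)-3-Ar-3,4-dihydro-2H-1-benzopyran | COc1ccc([C@@H]2COc3c(Br)c(OCOC)cc(OC)c3C2)c(OCOC)c1CC=C(C)C | intermediate
29 | [(3R)-5-methoxy-7-(methoxymethoxy)-3-Ar-3,4-dihydro-2H-1-benzopyran-8-yl]lithium (formed in the flask) | COc1ccc([C@@H]2COc3c([Li])c(OCOC)cc(OC)c3C2)c(OCOC)c1CC=C(C)C | intermediate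
30 | (3R)-5-methoxy-7-(methoxymethoxy)-3-Ar-3,4-dihydro-2H-1-benzopyran-8-carbaldehyde | COc1ccc([C@@H]2COc3c(C=O)c(OCOC)cc(OC)c3C2)c(OCOC)c1CC=C(C)C | intermediate
31 | (3R)-7-hydroxy-3-[2-hydroxy-4-methoxy-3-(3-methylbut-2-en-1-yl)phenyl]-5-methoxy-3,4-dihydro-2H-1-benzopyran-8-carbaldehyde | COc1ccc([C@@H]2COc3c(C=O)c(O)cc(OC)c3C2)c(O)c1CC=C(C)C | target

## Summary

Total step count: 17.
Longest linear sequence: 11 steps (steps 1–6 then 13–17; the ring B branch, steps 7–12 then 13–17, is equally long).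

Three steps most likely to fail:

Step 14. The cascade depends on the Boc shift and on hydride capturing the o-quinone methide before it tautomerises to a styrene. The fallback separates the events and removes the benzylic oxygen by ionic hydrogenation after ring closure. It sets out from 22: LiBH4 in THF/MeOH at −20 °C with a cold quench lets the Boc-diol 23 be isolated. Piperidine in CH2Cl2 at 0 °C then removes the aryl carbonate by aminolysis to give 2-bromo-6-[(1S,2R)-1,3-dihydroxy-2-Ar-propyl]-5-methoxy-3-(methoxymethoxy)phenol F7. Mitsunobu closure (PPh3, DIAD, THF) gives (3R,4S)-8-bromo-5-methoxy-7-(methoxymethoxy)-3-Ar-3,4-dihydro-2H-1-benzopyran-4-ol F8. Et3SiH (10 equiv) and BF3·OEt2 in CH2Cl2 at −78 °C reduce the 4-OH, the large excess of silane being there to outrun capture of the C4 cation by the 2'-oxygen. The fallback comes back to the route at 28, bypassing 26.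

Step 13. Aldehyde 9 is di-ortho-substituted and still carries a para alkoxy donor, so the aldol addition may be slow or reversible. The fallback makes the electrophile more reactive rather than forcing the conditions. It sets out from 7: Boc2O (2.5 equiv) with DMAP gives di-tert-butyl (2-bromo-4-formyl-5-methoxy-1,3-phenylene) bis(carbonate) F3. The same boron enolate 21 adds to it to give (4S)-4-benzyl-3-[(2S,3S)-3-{3-bromo-2,4-bis[(tert-butoxycarbonyl)oxy]-6-methoxyphenyl}-3-hydroxy-2-Ar-propanoyl]-1,3-oxazolidin-2-one F4. LiBH4 (THF/H2O, 0 °C → rt) followed by 1 M NaOH performs the reductive cleavage and quinone-methide reduction and hydrolyses the remaining aryl carbonate to 2-bromo-4-[(2R)-3-hydroxy-2-Ar-propyl]-5-methoxybenzene-1,3-diol F5. Mitsunobu closure gives (3R)-8-bromo-5-methoxy-3-Ar-3,4-dihydro-2H-1-benzopyran-7-ol F6, and MOMCl/K2CO3 in acetone brings the route back at 28.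

Step 9. Deprotonation at the benzylic–allylic CH2 can compete with ring lithiation, the epoxide opening can be sluggish, and steps 10–11 pass through a sensitive arylacetaldehyde. The fallback sets out from 13: the same lithiation is quenched with DMF, a fast and clean trap, to give 4-methoxy-2-(methoxymethoxy)-3-(3-methylbut-2-en-1-yl)benzaldehyde F1. Van Leusen reductive cyanation (TosMIC, t-BuOK, DME, −40 °C; then MeOH, reflux) homologates it to 2-Ar-acetonitrile F2. KOH in EtOH/H2O at reflux hydrolyses the nitrile, and the fallback comes back at acid 17, so steps 10 and 11 fall away. It does not cure a failure of the lithiation itself.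

## Further compounds

F1 | step 9 | 4-methoxy-2-(methoxymethoxy)-3-(3-methylbut-2-en-1-yl)benzaldehyde | COCOc1c(C=O)ccc(OC)c1CC=C(C)C
F2 | step 9 | 2-[4-methoxy-2-(methoxymethoxy)-3-(3-methylbut-2-en-1-yl)phenyl]acetonitrile | COCOc1c(CC#N)ccc(OC)c1CC=C(C)C
F3 | step 13 | di-tert-butyl (2-bromo-4-formyl-5-methoxy-1,3-phenylene) bis(carbonate) | COc1cc(OC(=O)OC(C)(C)C)c(Br)c(OC(=O)OC(C)(C)C)c1C=O
F4 | step 13 | (4S)-4-benzyl-3-[(2S,3S)-3-{3-bromo-2,4-bis[(tert-butoxycarbonyl)oxy]-6-methoxyphenyl}-3-hydroxy-2-Ar-propanoyl]-1,3-oxazolidin-2-one | O=C1OC[C@H](Cc2ccccc2)N1C(=O)[C@@H](c3ccc(OC)c(CC=C(C)C)c3OCOC)[C@H](O)c4c(OC)cc(OC(=O)OC(C)(C)C)c(Br)c4OC(=O)OC(C)(C)C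
F5 | step 13 | 2-bromo-4-[(2R)-3-hydroxy-2-Ar-propyl]-5-methoxybenzene-1,3-diol | OC[C@@H](c1ccc(OC)c(CC=C(C)C)c1OCOC)Cc2c(OC)cc(O)c(Br)c2O
F6 | step 13 | (3R)-8-bromo-5-methoxy-3-Ar-3,4-dihydro-2H-1-benzopyran-7-ol | COc1ccc([C@@H]2COc3c(Br)c(O)cc(OC)c3C2)c(OCOC)c1CC=C(C)C
F7 | step 14 | 2-bromo-6-[(1S,2R)-1,3-dihydroxy-2-Ar-propyl]-5-methoxy-3-(methoxymethoxy)phenol | OC[C@@H](c1ccc(OC)c(CC=C(C)C)c1OCOC)[C@H](O)c2c(OC)cc(OCOC)c(Br)c2O
F8 | step 14 | (3R,4S)-8-bromo-5-methoxy-7-(methoxymethoxy)-3-Ar-3,4-dihydro-2H-1-benzopyran-4-ol | C1[C@@H](c2ccc(OC)c(CC=C(C)C)c2OCOC)[C@H](O)c3c(OC)cc(OCOC)c(Br)c3O1
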